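**Retrosynthetic overview**

1. Locants follow the acyclic C25 skeleton: ring = C1–C14, C14 = stereocentre, C3 carries CH2OH, side chain = C15–C19. The target comes from its methyl ester by 1,2-reduction; the only ring (14-membered carbocycle) is closed at C2=C3 by an intramolecular Z-selective Still–Gennari olefination.
2. The seco aldehyde comes from a C–O bond construction: O-vinylation of an (R)-configured secondary allylic alcohol (C16–OH), then [3,3] shift of the allyl vinyl ether. This relays C16–O into the C14 stereocentre, sets the (E)-C15=C16 olefin and frees the C2 aldehyde.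
3. The (R)-carbinol is set by a new chiral-phosphoric-acid-catalysed linear prenylation of an (E)-enal with an α,α-dimethylallyl boronate.
4. The enal chain (C4–C16, 6E and 10Z olefins) comes from nerylacetone: methyl ketone to alkyne, Zr-catalysed methylalumination/oxirane opening, iodide, SeO2 oxidation of the terminal (E)-methyl group. The phosphonate carbon (C3) is attached by alkylation.
5. Ring order: one ring only, formed in step 9.

Assumption: nerylacetone is bought as the single (5Z) isomer; the phosphonate-bearing carbon of the three phosphonate intermediates is a mixture of epimers, left undefined in their SMILES, and disappears in the ring closure.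

**Route**

Step 1
Reactants: 1 nerylacetone [(5Z)-6,10-dimethylundeca-5,9-dien-2-one]
Product: 3 (5Z)-6,10-dimethylundeca-5,9-dien-1-yne, via enol phosphate 2 (not isolated)
Conditions: LiN(iPr)2, THF, −78 °C; ClP(O)(OEt)2, −78 → 20 °C; LiN(iPr)2 (2.3 equiv), −78 → 20 °C; H2O
Reagents that add atoms: none
Why: Kinetic enolate O-phosphorylation at the methyl side followed by double elimination (Negishi methyl ketone to alkyne conversion) gives the terminal alkyne and leaves the (Z)-olefin untouched.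

Step 2
Reactants: 3 (5Z)-6,10-dimethylundeca-5,9-dien-1-yne
Product: 6 (3E,7Z)-4,8,12-trimethyltrideca-3,7,11-trien-1-ol, via alkenylalane 4 (not isolated), via lithium alanate 5 (not isolated)
Conditions: AlMe3 (2 equiv), Cp2ZrCl2 (0.25 equiv), ClCH2CH2Cl, 20 °C; evaporate; n-BuLi, hexane–THF, 0 °C; oxirane, 0 → 20 °C; aqueous work-up
Reagents that add atoms: trimethylaluminium C[Al](C)C; oxirane C1CO1
Why: Zr-catalysed syn-methylalumination (Negishi carboalumination) fixes the (E)-C6=C7 olefin, and the derived alanate opens oxirane with retention at the alkenyl carbon to add C5 and C4.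

Step 3
Reactants: 6 (3E,7Z)-4,8,12-trimethyltrideca-3,7,11-trien-1-ol
Product: 7 (6Z,10E)-13-iodo-2,6,10-trimethyltrideca-2,6,10-triene
Conditions: PPh3, imidazole, iodine, CH2Cl2, 0 °C
Reagents that add atoms: iodine [I][I]
Why: Appel-type iodination of the primary alcohol under buffered conditions does not touch the trisubstituted olefins.

Step 4
Reactants: 7 (6Z,10E)-13-iodo-2,6,10-trimethyltrideca-2,6,10-triene
Product: 9 (2E,6Z,10E)-13-iodo-2,6,10-trimethyltrideca-2,6,10-trienal, via allylic alcohol 8 (not isolated)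
Conditions: SeO2 (0.3 equiv), t-BuOOH (decane solution, 2.5 equiv), salicylic acid (0.1 equiv), CH2Cl2, 0 → 20 °C; then MnO2 (15 equiv), 20 °C
Reagents that add atoms: selenium dioxide O=[Se]=O; tert-butyl hydroperoxide CC(C)(C)OO
Why: Riley allylic oxidation (ene then [2,3] shift) prefers the (E)-methyl group of the terminal isopropylidene unit, and MnO2 then oxidises only the new allylic alcohol to the (E)-enal.

Step 5
Reactants: 10 1-chloro-3-methylbut-2-ene (prenyl chloride); 11 2-isopropoxy-4,4,5,5-tetramethyl-1,3,2-dioxaborolane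
Product: 13 4,4,5,5-tetramethyl-2-(2-methylbut-3-en-2-yl)-1,3,2-dioxaborolane, via Grignard reagent 12 (not isolated)
Conditions: Mg turnings, THF, 0 °C (slow addition of 10); then 11, −78 → 20 °C; aq. NH4Cl
Reagents that add atoms: none
Why: The allylic Grignard reagent attacks the borate through its γ-carbon (SE2' borylation), giving the tertiary α,α-dimethylallyl boronate, which as a pinacol ester does not undergo 1,3-boron shift at room temperature.

Step 6
Reactants: 9 (2E,6Z,10E)-13-iodo-2,6,10-trimethyltrideca-2,6,10-trienal; 13 4,4,5,5-tetramethyl-2-(2-methylbut-3-en-2-yl)-1,3,2-dioxaborolane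
Product: 15 (5R,6E,10Z,14E)-17-iodo-2,6,10,14-tetramethylheptadeca-2,6,10,14-tetraen-5-ol, via borate ester 14 (not isolated)
Conditions: (R)-3,3'-bis(2,4,6-triisopropylphenyl)-1,1'-binaphthyl-2,2'-diyl hydrogen phosphate [(R)-TRIP, 10 mol%], 13 (1.5 equiv), 4 Å molecular sieves, toluene, −30 → 0 °C; aq. NaHCO3
Reagents that add atoms: none
Why: Proposed new method: chiral-phosphoric-acid-catalysed enantioselective linear prenylation of an α-branched enal with a tertiary allyl pinacol boronate, not yet shown for α,α-disubstituted allylboronates; the boronate can only transfer through its unsubstituted γ-CH2 in a closed chair transition state (giving CH2–CH=CMe2 with no E/Z issue) while the acid hydrogen-bonds to a boronate oxygen and the formyl C–H to select the aldehyde face, as in the closest known reaction, the phosphoric-acid-catalysed allyl- and crotylboration of aldehydes with pinacol boronates, where the (R)-acid gives the (R)-carbinol needed here at C16 (the (S)-acid is used if the sense proves opposite).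

Step 7
Reactants: 15 (5R,6E,10Z,14E)-17-iodo-2,6,10,14-tetramethylheptadeca-2,6,10,14-tetraen-5-ol; 16 methyl 2-[bis(2,2,2-trifluoroethoxy)phosphoryl]acetate
Product: 17 methyl (5E,9Z,13E,15R)-2-[bis(2,2,2-trifluoroethoxy)phosphoryl]-15-hydroxy-6,10,14,18-tetramethylnonadeca-5,9,13,17-tetraenoate (C2 epimers)
Conditions: NaH, 16 (2.5 equiv), DMF, 0 °C; then 15, 20 → 45 °C
Reagents that add atoms: none
Why: SN2 C-alkylation of the preformed sodium phosphonoacetate by the primary iodide; excess 16 suppresses dialkylation and the weakly basic anion leaves the free secondary alcohol alone.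

Step 8
Reactants: 17 methyl (5E,9Z,13E,15R)-2-[bis(2,2,2-trifluoroethoxy)phosphoryl]-15-hydroxy-6,10,14,18-tetramethylnonadeca-5,9,13,17-tetraenoate
Product: 19 methyl (5E,9Z,13R,14E)-2-[bis(2,2,2-trifluoroethoxy)phosphoryl]-6,10,14,18-tetramethyl-13-(2-oxoethyl)nonadeca-5,9,14,17-tetraenoate (C2 epimers), via vinyl ether 18 (not isolated)
Conditions: Pd(OCOCF3)2 (5 mol%), 4,7-diphenyl-1,10-phenanthroline (5 mol%), Et3N (10 mol%), butyl vinyl ether, 75 °C; filter through basic alumina, evaporate; xylene, 140 °C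
Reagents that add atoms: butyl vinyl ether C=COCCCC
Why: Palladium-catalysed transfer vinylation makes the O–vinyl C–O bond without breaking the carbinol C–O bond, and the allyl vinyl ether then undergoes a chair-like Claisen [3,3] rearrangement with the prenylmethyl group pseudo-equatorial, so the (R)-carbinol becomes the (R) all-carbon centre C14 and the (E)-C15=C16 olefin while the C2 aldehyde is unveiled.

Step 9
Reactants: 19 methyl (5E,9Z,13R,14E)-2-[bis(2,2,2-trifluoroethoxy)phosphoryl]-6,10,14,18-tetramethyl-13-(2-oxoethyl)nonadeca-5,9,14,17-tetraenoate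
Product: 20 methyl (1Z,4R,7Z,11E)-7,11-dimethyl-4-[(2E)-6-methylhepta-2,5-dien-2-yl]cyclotetradeca-1,7,11-triene-1-carboxylate
Conditions: KN(SiMe3)2, 18-crown-6, THF, −78 → −20 °C, 19 added by syringe pump (final 1 mM)
Reagents that add atoms: none
Why: Intramolecular Horner–Wadsworth–Emmons reaction of the Still–Gennari phosphonate under dissociating conditions and high dilution closes the 14-membered ring with kinetic (Z)-selectivity (C1 cis to CO2Me), and C14, which is β to the aldehyde, cannot epimerise.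

Step 10
Reactants: 20 methyl (1Z,4R,7Z,11E)-7,11-dimethyl-4-[(2E)-6-methylhepta-2,5-dien-2-yl]cyclotetradeca-1,7,11-triene-1-carboxylate
Product: 21 [(1Z,4R,7Z,11E)-7,11-dimethyl-4-[(2E)-6-methylhepta-2,5-dien-2-yl]cyclotetradeca-1,7,11-trien-1-yl]methanol (CNP0288338.1)
Conditions: iBu2AlH (2.5 equiv), CH2Cl2, −78 °C; Rochelle salt work-up
Reagents that add atoms: none
Why: 1,2-Reduction of the enoate by the aluminium hydride at low temperature gives the allylic alcohol without conjugate reduction or olefin isomerisation.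

**Compound list**

1 | nerylacetone, (5Z)-6,10-dimethylundeca-5,9-dien-2-one | CC(=O)CC/C=C(/C)CCC=C(C)C | starting material
2 | diethyl (5Z)-6,10-dimethylundeca-1,5,9-trien-2-yl phosphate | C=C(OP(=O)(OCC)OCC)CC/C=C(/C)CCC=C(C)C | intermediate
3 | (5Z)-6,10-dimethylundeca-5,9-dien-1-yne | C#CCC/C=C(/C)CCC=C(C)C | intermediate
4 | dimethyl[(1E,5Z)-2,6,10-trimethylundeca-1,5,9-trien-1-yl]alane | C[Al](C)/C=C(\C)CC/C=C(/C)CCC=C(C)C | intermediate
5 | lithium butyl(dimethyl)[(1E,5Z)-2,6,10-trimethylundeca-1,5,9-trien-1-yl]aluminate | [Li+].CCCC[Al-](C)(C)/C=C(\C)CC/C=C(/C)CCC=C(C)C | intermediate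
6 | (3E,7Z)-4,8,12-trimethyltrideca-3,7,11-trien-1-ol | OCC/C=C(\C)CC/C=C(/C)CCC=C(C)C | intermediate
7 | (6Z,10E)-13-iodo-2,6,10-trimethyltrideca-2,6,10-triene | ICC/C=C(\C)CC/C=C(/C)CCC=C(C)C | intermediate
8 | (2E,6Z,10E)-13-iodo-2,6,10-trimethyltrideca-2,6,10-trien-1-ol | ICC/C=C(\C)CC/C=C(/C)CC/C=C(\C)CO | intermediate
9 | (2E,6Z,10E)-13-iodo-2,6,10-trimethyltrideca-2,6,10-trienal | ICC/C=C(\C)CC/C=C(/C)CC/C=C(\C)C=O | intermediate
10 | 1-chloro-3-methylbut-2-ene (prenyl chloride) | CC(C)=CCCl | starting material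
11 | 2-isopropoxy-4,4,5,5-tetramethyl-1,3,2-dioxaborolane | CC(C)OB1OC(C)(C)C(C)(C)O1 | starting material
12 | (3-methylbut-2-en-1-yl)magnesium chloride | CC(C)=CC[Mg]Cl | intermediate
13 | 4,4,5,5-tetramethyl-2-(2-methylbut-3-en-2-yl)-1,3,2-dioxaborolane | C=CC(C)(C)B1OC(C)(C)C(C)(C)O1 | intermediate
14 | 2-{[(5R,6E,10Z,14E)-17-iodo-2,6,10,14-tetramethylheptadeca-2,6,10,14-tetraen-5-yl]oxy}-4,4,5,5-tetramethyl-1,3,2-dioxaborolane | ICC/C=C(\C)CC/C=C(/C)CC/C=C(\C)[C@H](OB1OC(C)(C)C(C)(C)O1)CC=C(C)C | intermediate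
15 | (5R,6E,10Z,14E)-17-iodo-2,6,10,14-tetramethylheptadeca-2,6,10,14-tetraen-5-ol | ICC/C=C(\C)CC/C=C(/C)CC/C=C(\C)[C@H](O)CC=C(C)C | intermediate
16 | methyl 2-[bis(2,2,2-trifluoroethoxy)phosphoryl]acetate | COC(=O)CP(=O)(OCC(F)(F)F)OCC(F)(F)F | starting material
17 | methyl (5E,9Z,13E,15R)-2-[bis(2,2,2-trifluoroethoxy)phosphoryl]-15-hydroxy-6,10,14,18-tetramethylnonadeca-5,9,13,17-tetraenoate (C2 epimers) | COC(=O)C(CC/C=C(\C)CC/C=C(/C)CC/C=C(\C)[C@H](O)CC=C(C)C)P(=O)(OCC(F)(F)F)OCC(F)(F)F | intermediate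
18 | methyl (5E,9Z,13E,15R)-2-[bis(2,2,2-trifluoroethoxy)phosphoryl]-15-(ethenyloxy)-6,10,14,18-tetramethylnonadeca-5,9,13,17-tetraenoate (C2 epimers) | COC(=O)C(CC/C=C(\C)CC/C=C(/C)CC/C=C(\C)[C@H](OC=C)CC=C(C)C)P(=O)(OCC(F)(F)F)OCC(F)(F)F | intermediate
19 | methyl (5E,9Z,13R,14E)-2-[bis(2,2,2-trifluoroethoxy)phosphoryl]-6,10,14,18-tetramethyl-13-(2-oxoethyl)nonadeca-5,9,14,17-tetraenoate (C2 epimers) | COC(=O)C(CC/C=C(\C)CC/C=C(/C)CC[C@H](CC=O)/C(C)=C/CC=C(C)C)P(=O)(OCC(F)(F)F)OCC(F)(F)F | intermediate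
20 | methyl (1Z,4R,7Z,11E)-7,11-dimethyl-4-[(2E)-6-methylhepta-2,5-dien-2-yl]cyclotetradeca-1,7,11-triene-1-carboxylate | CC(C)=CC/C=C(\C)[C@H]1C/C=C(\C(=O)OC)CC/C=C(\C)CC/C=C(/C)CC1 | intermediate
21 | [(1Z,4R,7Z,11E)-7,11-dimethyl-4-[(2E)-6-methylhepta-2,5-dien-2-yl]cyclotetradeca-1,7,11-trien-1-yl]methanol | CC(C)=CC/C=C(\C)[C@H]1C/C=C(\CO)CC/C=C(\C)CC/C=C(/C)CC1 | target

**Step count and risks**

Total step count: 10. Longest linear sequence: 9 steps (steps 1–4 and 6–10, from nerylacetone); step 5 is a one-step side branch.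

The three steps most likely to fail:

Step 6 (the proposed new prenylation). The hindered tertiary boronate may add slowly, the enantioselectivity is untested, and acid-promoted 1,3-boron shift of 13 would give the branched adduct. Fallback with known chemistry, setting out from 9 and coming back at 15: the same phosphoric acid catalyses allylboration of 9 with commercial 2-allyl-4,4,5,5-tetramethyl-1,3,2-dioxaborolane (toluene, 4 Å molecular sieves, −30 °C). This gives the borate 2-{[(4R,5E,9Z,13E)-16-iodo-5,9,13-trimethylhexadeca-1,5,9,13-tetraen-4-yl]oxy}-4,4,5,5-tetramethyl-1,3,2-dioxaborolane F1, hydrolysed on work-up to the homoallylic alcohol (4R,5E,9Z,13E)-16-iodo-5,9,13-trimethylhexadeca-1,5,9,13-tetraen-4-ol F2. Cross-metathesis of F2 with 2-methyl-2-butene (second-generation Grubbs catalyst RuCl2(=CHPh)(PCy3)(H2IMes), 40 °C) turns the terminal vinyl group into the prenyl end and gives 15. This costs one more linear step.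

Step 9 (macrocyclic olefination). Oligomerisation or an eroded Z:E ratio is possible in the ring-closing mode. Fallback, setting out from 15 and coming back at 20: the olefin geometry is fixed intermolecularly and the ring is closed by an sp3–sp2 Negishi coupling instead. 15 is O-vinylated and rearranged under the step 8 conditions to the vinyl ether (5R,6E,10Z,14E)-5-(ethenyloxy)-17-iodo-2,6,10,14-tetramethylheptadeca-2,6,10,14-tetraene F3 and then the aldehyde (3R,6Z,10E)-13-iodo-6,10-dimethyl-3-[(2E)-6-methylhepta-2,5-dien-2-yl]trideca-6,10-dienal F4. The brominated Still–Gennari reagent methyl 2-bromo-2-[bis(2,2,2-trifluoroethoxy)phosphoryl]acetate F5 is made from 16 (NaH, then N-bromosuccinimide). Its Horner–Wadsworth–Emmons reaction with F4 (KN(SiMe3)2, 18-crown-6, THF, −78 °C) gives the bromo enoate methyl (2E,5R,8Z,12E)-2-bromo-15-iodo-8,12-dimethyl-5-[(2E)-6-methylhepta-2,5-dien-2-yl]pentadeca-2,8,12-trienoate F6, with the chain CH2 trans to Br. Zinc insertion into the primary iodide (Zn dust, LiCl, THF) gives the alkylzinc reagent {(3E,7Z,11R,13E)-14-bromo-15-methoxy-4,8-dimethyl-11-[(2E)-6-methylhepta-2,5-dien-2-yl]-15-oxopentadeca-3,7,13-trien-1-yl}zinc iodide F7. Slow addition of F7 to Pd(OAc)2 and 2-dicyclohexylphosphino-2',6'-dimethoxybiphenyl in THF at 50 °C (high dilution) couples with retention at the vinyl bromide and gives 20.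

Step 4 (allylic oxidation of a triene). Site selectivity for the terminal (E)-methyl group is only moderate, and over-oxidation or internal oxidation lowers the yield. Fallback, setting out from 7 and coming back at 9: olefin cross-metathesis of the terminal isopropylidene group of 7 with methacrolein (second-generation Hoveyda–Grubbs catalyst RuCl2(=CH-C6H4-2-OiPr)(H2IMes), CH2Cl2, 40 °C) installs the (E)-2-methyl enal directly. It makes no new compound (F0).

**Further compounds**

F1 | step 6 | 2-{[(4R,5E,9Z,13E)-16-iodo-5,9,13-trimethylhexadeca-1,5,9,13-tetraen-4-yl]oxy}-4,4,5,5-tetramethyl-1,3,2-dioxaborolane | ICC/C=C(\C)CC/C=C(/C)CC/C=C(\C)[C@H](OB1OC(C)(C)C(C)(C)O1)CC=C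
F2 | step 6 | (4R,5E,9Z,13E)-16-iodo-5,9,13-trimethylhexadeca-1,5,9,13-tetraen-4-ol | ICC/C=C(\C)CC/C=C(/C)CC/C=C(\C)[C@H](O)CC=C
F3 | step 9 | (5R,6E,10Z,14E)-5-(ethenyloxy)-17-iodo-2,6,10,14-tetramethylheptadeca-2,6,10,14-tetraene | ICC/C=C(\C)CC/C=C(/C)CC/C=C(\C)[C@H](OC=C)CC=C(C)C
F4 | step 9 | (3R,6Z,10E)-13-iodo-6,10-dimethyl-3-[(2E)-6-methylhepta-2,5-dien-2-yl]trideca-6,10-dienal | ICC/C=C(\C)CC/C=C(/C)CC[C@H](CC=O)/C(C)=C/CC=C(C)C
F5 | step 9 | methyl 2-bromo-2-[bis(2,2,2-trifluoroethoxy)phosphoryl]acetate | COC(=O)C(Br)P(=O)(OCC(F)(F)F)OCC(F)(F)F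
F6 | step 9 | methyl (2E,5R,8Z,12E)-2-bromo-15-iodo-8,12-dimethyl-5-[(2E)-6-methylhepta-2,5-dien-2-yl]pentadeca-2,8,12-trienoate | ICC/C=C(\C)CC/C=C(/C)CC[C@H](C/C=C(/Br)C(=O)OC)/C(C)=C/CC=C(C)C
F7 | step 9 | {(3E,7Z,11R,13E)-14-bromo-15-methoxy-4,8-dimethyl-11-[(2E)-6-methylhepta-2,5-dien-2-yl]-15-oxopentadeca-3,7,13-trien-1-yl}zinc iodide | I[Zn]CC/C=C(\C)CC/C=C(/C)CC[C@H](C/C=C(/Br)C(=O)OC)/C(C)=C/CC=C(C)C
F0 | step 4 | none | none
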